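The earlier runs and the new flask are simulated with made-up constants, and the scatter is random.

A small charge of free catalyst, 14.0 % of the substrate charged in oak and 9.33 % in alder, serves both runs, and the next run must choose what to change.

| setting | oak | alder | flask |
|---|---|---|---|
| substrate | 0.020 M | 0.030 M | 0.020 M |
| free catalyst | 2.8 mM | 2.8 mM | 2.8 mM |
| remark | the very flask that is asked about, followed so far | run made earlier |  |

| run | time / min | product / % | substrate / % |
|---|---|---|---|
| oak | 2.50 | 3.0 | 97.4 |
| oak | 6.00 | 6.5 | 94.3 |
| oak | 12.0 | 11.8 | 88.2 |
| oak | 20.0 | 19.4 | 80.7 |
| oak | 25.0 | 23.2 | 76.7 |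
| oak | 40.0 | 34.1 | 66.3 |
| oak | 50.0 | 39.5 | 60.1 |
| alder | 15.0 | 14.7 | 85.3 |
| alder | 30.0 | 26.5 | 73.2 |
| alder | 50.0 | 39.5 | 60.3 |
| alder | 60.0 | 45.1 | 54.7 |
| alder | 80.0 | 54.0 | 46.2 |
| alder | 90.0 | 57.7 | 42.8 |
| alder | 120 | 66.2 | 33.4 |

(each reading ± 0.3 percentage points)

- apparent order in free catalyst when 50 % of the substrate are converted (percent change of the rate of making product for one percent more free catalyst charged)

- no earlier run changes the charge of free catalyst; that part of a forecast is a guess

The substrate charge can stay: oak and alder differ in it, yet both show 39.5 % product at 50.0 min. Conversion therefore follows clock time. The catalyst charge was never varied, so I guess that rate goes as free catalyst and that free catalyst is lost by a first-order step (deactivation). A lasting catalyst then sets the zero of the scale, an apparent order of one.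

Let L be the logarithm of the inverse substrate fraction and s the free share of the catalyst charged. Then s falls in a straight line with L, and the catalyst lost by a given conversion is a fixed amount whatever the charge. One percent more charge thus gives the inverse of s in percent more free catalyst there, and that inverse is the order.

With equal time steps, L at the later time over L at the earlier, less one, reads s at the earlier time. Alder at 60.0 min and 120 min gives 81.8 %, hence a slope 0.302. This wear is the share of the charge lost per unit of L. At 50 % conversion, s is 79.1 %, so I reckon an order of 1.26. The next run therefore keeps the substrate and changes the free catalyst.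

The forecast gives 1.18, lower than my reckoning, on the grounds “Since this tracks clock time, the catalyst is apparently dying”.

The flask gives 1.2.

    substrate + free catalyst → free catalyst + product (k = 0.0650 /M/s)
    free catalyst → spent catalyst (k = 5.10 × 10⁻⁵ /s)

Free catalyst has a half-life of 3.78 h against 1.2 h for substrate by its step at 0.743 h. At 50 % conversion, reached at 1.18 h, spent catalyst holds 19.4 %, which leaves a free share of 80.6 %, whose inverse is 1.24. At 2.50 h the flask holds substrate 26.9 %, for which the wear of 0.302 read from alder reckons a free share of 60.3 %, and free catalyst stands at 63.2 %.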